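**Plan**

- Oxolane numbering of the target: O1, C2 (CH2), C3 (OH), C4 (4-methoxyphenyl), C5 (carbinol side chain). Retrosynthesis first removes the C3–H bond (ketone reduction) and the C4–H and C5–H bonds (hydrogenation), which leads back to a 3(2H)-furanone and then to an aromatic 3-hydroxyfuran-2-carboxylate.
- The furan is cut at O1–C5 and C2–C3 into methyl glycolate and a 3-chloro-2-arylacrylate. The acrylate is cut at its C2–C3 bond (Claisen) into methyl 4-methoxyphenylacetate and an (R)-mandelic Weinreb amide.
- Enabling feature: the ring CH2 (C2) lies between the ring oxygen O1 and the oxygen-bearing C3. This is a glycolic acid unit, an O-nucleophile and, as its ester enolate, a C-nucleophile. C5–C4(aryl)–C3 is the β-carbon, α-carbon and carboxyl carbon of a 2-arylacrylate, a 1,3-dielectrophile. The oxolan-3-ol ring is thus the reduced form of a 3-hydroxyfuran-2-carboxylate, whose extra ester is a removable activating group.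
- Forward: the chain is assembled in steps 1–5, the only ring is closed in step 6, the ester helper leaves in step 7, and the ring is saturated in steps 9 and 10.
- Stereochemistry: the carbinol centre comes from asymmetric transfer hydrogenation (step 1). Its hydroxyl directs the hydrogenation that sets C4 and C5 cis (step 9). Hydride attack anti to these two substituents sets C3 (step 10).

Key step: step 6

Remark: 6 is a keto/enol mixture that is epimeric at C2, and 7 and 9 are E/Z mixtures; all converge in step 6, so only the carbinol centre is specified in their SMILES.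

**Step 1**
Reactants: 1 ethyl 2-(3,4-dimethoxyphenyl)-2-oxoacetate
Product: 2 ethyl (2R)-2-(3,4-dimethoxyphenyl)-2-hydroxyacetate
Conditions: RuCl[(S,S)-TsDPEN](p-cymene) (1 mol%), HCO2H/Et3N (5:2), DMF, 25 °C
Reagents that add atoms: none
Why: Noyori–Ikariya asymmetric transfer hydrogenation of an aryl α-keto ester, in which hydride goes to the ketone face exposed by the CH/π contact between the aryl ring and the p-cymene ligand, which with the (S,S)-ligand should give the (R)-alcohol (R because the ester outranks the aryl group), the ester and aryl ethers being inert.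

**Step 2**
Reactants: 2 ethyl (2R)-2-(3,4-dimethoxyphenyl)-2-hydroxyacetate
Product: 3 ethyl (2R)-2-[(tert-butyldimethylsilyl)oxy]-2-(3,4-dimethoxyphenyl)acetate
Conditions: TBSCl, imidazole, DMF, 23 °C
Reagents that add atoms: tert-butyldimethylsilyl chloride, CC(C)(C)[Si](C)(C)Cl
Why: Standard imidazole-promoted silylation of a secondary alcohol, which blocks the hydroxyl against the bases of steps 3 to 7 and does not touch the stereocentre.

**Step 3**
Reactants: 3 ethyl (2R)-2-[(tert-butyldimethylsilyl)oxy]-2-(3,4-dimethoxyphenyl)acetate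
Product: 4 (2R)-2-[(tert-butyldimethylsilyl)oxy]-2-(3,4-dimethoxyphenyl)-N-methoxy-N-methylacetamide
Conditions: MeNH(OMe)·HCl, i-PrMgCl, THF, −20 °C
Reagents that add atoms: N,O-dimethylhydroxylamine hydrochloride, CNOC.Cl
Why: Weinreb amide formation by aminolysis of the ester with the chloromagnesium amide of N,O-dimethylhydroxylamine at low temperature, where acyl substitution should outrun deprotonation of the benzylic α-hydrogen so that the (R)-centre is kept.

**Step 4**
Reactants: 4 (2R)-2-[(tert-butyldimethylsilyl)oxy]-2-(3,4-dimethoxyphenyl)-N-methoxy-N-methylacetamide; 5 methyl 2-(4-methoxyphenyl)acetate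
Product: 6 methyl (4R)-4-[(tert-butyldimethylsilyl)oxy]-4-(3,4-dimethoxyphenyl)-2-(4-methoxyphenyl)-3-oxobutanoate
Conditions: 5, LiN(SiMe3)2, THF, −78 °C; then 4, −78 → −20 °C; cold 1 M HCl
Reagents that add atoms: none
Why: Crossed Claisen-type acylation of the lithium enolate of 5 by a Weinreb amide, whose chelated tetrahedral adduct releases the ketone only on work-up, so that no second addition occurs and the weakly basic arylacetate enolate should leave the (R)-centre intact, the new labile centre at C2 being lost in step 5.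

**Step 5**
Reactants: 6 methyl (4R)-4-[(tert-butyldimethylsilyl)oxy]-4-(3,4-dimethoxyphenyl)-2-(4-methoxyphenyl)-3-oxobutanoate
Product: 7 methyl (4R)-4-[(tert-butyldimethylsilyl)oxy]-3-chloro-4-(3,4-dimethoxyphenyl)-2-(4-methoxyphenyl)but-2-enoate (E/Z mixture)
Conditions: Ph3PCl2, Et3N, MeCN, 23 → 50 °C
Reagents that add atoms: dichlorotriphenylphosphorane, ClP(Cl)(c1ccccc1)(c1ccccc1)c1ccccc1
Why: Deoxychlorination of the enol form of an α-aryl β-keto ester with a chlorophosphorane and amine base (Piers-type vinyl halide synthesis), in which the enol oxygen is bound to phosphorus and replaced by chloride through addition–elimination, turning the ketone carbon into a vinylogous acyl chloride position whose geometry is irrelevant.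

**Step 6**
Reactants: 7 methyl (4R)-4-[(tert-butyldimethylsilyl)oxy]-3-chloro-4-(3,4-dimethoxyphenyl)-2-(4-methoxyphenyl)but-2-enoate; 8 methyl glycolate (methyl 2-hydroxyacetate)
Product: 10 methyl 5-[(R)-[(tert-butyldimethylsilyl)oxy](3,4-dimethoxyphenyl)methyl]-3-hydroxy-4-(4-methoxyphenyl)furan-2-carboxylate, via glycolate enol ether 9 (not isolated)
Conditions: 8 (1.3 equiv), NaH (2.5 equiv), THF, 0 → 40 °C; cold dilute HCl to pH 5
Reagents that add atoms: none
Why: The sodium alkoxide of 8 adds to the chlorine-bearing β-carbon of acrylate 7 and chloride leaves (addition–elimination), which makes the ring bond O1–C5 and gives 9; the CH2 of 9, now flanked by the ether oxygen and its own ester, is deprotonated and attacks the arylacrylate ester carbonyl (Dieckmann), which makes the ring bond C2–C3, and loss of methoxide and enolization give the aromatic 3-hydroxyfuran as its sodium salt, the thermodynamic sink. The closest known reaction type is the Fiesselmann thiophene synthesis and its oxygen variant, in which a glycolate displaces halide from a β-halo-acrylate or a 2-halo(hetero)aryl ester and then closes by Dieckmann condensation to a 3-hydroxy(benzo)furan-2-carboxylate. The one ring closure is 5-exo-trig, carbanion onto ester carbonyl, and the O1–C5 bond is made intermolecularly before it. No stereocentre is formed: the (R)-carbinol centre is carried through and only its hydrogen must stay untouched. The step needs attack at the β-carbon instead of at an ester, a single Dieckmann direction and convergence of the E and Z isomers: the chloride makes C3 of 7 the only vinylogous acyl position, the acrylate α-carbon has no hydrogen so only the glycolate CH2 can become the nucleophile, and reversible alkoxide addition to the push–pull alkene of 9 interconverts the geometrical isomers until the one with the ester cis to the glycolate oxygen cyclizes. The carbinol hydrogen, γ to the ester in 7, is the weak point; it is protected by low temperature and, once the ring has formed, by the aromatic oxido-furan.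

**Step 7**
Reactants: 10 methyl 5-[(R)-[(tert-butyldimethylsilyl)oxy](3,4-dimethoxyphenyl)methyl]-3-hydroxy-4-(4-methoxyphenyl)furan-2-carboxylate
Product: 12 5-[(R)-[(tert-butyldimethylsilyl)oxy](3,4-dimethoxyphenyl)methyl]-4-(4-methoxyphenyl)furan-3(2H)-one, via furancarboxylic acid 11 (not isolated)
Conditions: LiOH, THF/MeOH/H2O, 60 °C; then AcOH to pH 4–5, 40 °C
Reagents that add atoms: none
Why: Saponification of the furan ester followed by decarboxylation of the 3-hydroxyfuran-2-carboxylic acid through its β-keto acid tautomer on mild acidification, a standard entry to 3(2H)-furanones, the carbinol centre being safe because the ring is an aromatic oxido-furan in base and the silyl ether stays on.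

**Step 8**
Reactants: 12 5-[(R)-[(tert-butyldimethylsilyl)oxy](3,4-dimethoxyphenyl)methyl]-4-(4-methoxyphenyl)furan-3(2H)-one
Product: 13 5-[(R)-(3,4-dimethoxyphenyl)(hydroxy)methyl]-4-(4-methoxyphenyl)furan-3(2H)-one
Conditions: Bu4NF, AcOH (1:1), THF, 0 → 23 °C
Reagents that add atoms: none
Why: Fluoride cleavage of the silyl ether, buffered with acetic acid so that neither the acidic ring CH2 nor the vinylogous carbinol hydrogen is exposed to base.

**Step 9**
Reactants: 13 5-[(R)-(3,4-dimethoxyphenyl)(hydroxy)methyl]-4-(4-methoxyphenyl)furan-3(2H)-one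
Product: 14 (4S,5S)-5-[(R)-(3,4-dimethoxyphenyl)(hydroxy)methyl]-4-(4-methoxyphenyl)oxolan-3-one
Conditions: [Ir(cod)(PCy3)(py)]PF6 (5 mol%), H2 (1–10 bar), CH2Cl2, 23 °C
Reagents that add atoms: none
Why: Hydroxyl-directed homogeneous hydrogenation of an allylic alcohol, in which A(1,3) strain against the cis 4-methoxyphenyl group holds the carbinol hydrogen in the alkene plane, the hydroxyl on one face binds iridium and both hydrogens are delivered to that face, which for the (R)-carbinol should set C5 as S (carbinol oxygen anti to O1) and C4 cis to it (4S,5S).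

**Step 10**
Reactants: 14 (4S,5S)-5-[(R)-(3,4-dimethoxyphenyl)(hydroxy)methyl]-4-(4-methoxyphenyl)oxolan-3-one
Product: 15 (3S,4R,5S)-5-[(R)-(3,4-dimethoxyphenyl)(hydroxy)methyl]-4-(4-methoxyphenyl)oxolan-3-ol
Conditions: LiBH(s-Bu)3 (2.5 equiv), THF, −78 °C; then H2O
Reagents that add atoms: none
Why: Reduction of a five-ring ketone next to a cis-4,5-disubstituted segment by a bulky trialkylborohydride, which attacks from the face opposite to the aryl group and the side chain and so places the new hydroxyl cis to both (3S), the low temperature keeping the epimerizable C4 centre intact.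

**Compound list**

1 | ethyl 2-(3,4-dimethoxyphenyl)-2-oxoacetate | CCOC(=O)C(=O)c1ccc(OC)c(OC)c1 | starting material
2 | ethyl (2R)-2-(3,4-dimethoxyphenyl)-2-hydroxyacetate | CCOC(=O)[C@H](O)c1ccc(OC)c(OC)c1 | intermediate
3 | ethyl (2R)-2-[(tert-butyldimethylsilyl)oxy]-2-(3,4-dimethoxyphenyl)acetate | CCOC(=O)[C@H](O[Si](C)(C)C(C)(C)C)c1ccc(OC)c(OC)c1 | intermediate
4 | (2R)-2-[(tert-butyldimethylsilyl)oxy]-2-(3,4-dimethoxyphenyl)-N-methoxy-N-methylacetamide | CON(C)C(=O)[C@H](O[Si](C)(C)C(C)(C)C)c1ccc(OC)c(OC)c1 | intermediate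
5 | methyl 2-(4-methoxyphenyl)acetate | COC(=O)Cc1ccc(OC)cc1 | starting material
6 | methyl (4R)-4-[(tert-butyldimethylsilyl)oxy]-4-(3,4-dimethoxyphenyl)-2-(4-methoxyphenyl)-3-oxobutanoate | COC(=O)C(c1ccc(OC)cc1)C(=O)[C@H](O[Si](C)(C)C(C)(C)C)c1ccc(OC)c(OC)c1 | intermediate
7 | methyl (4R)-4-[(tert-butyldimethylsilyl)oxy]-3-chloro-4-(3,4-dimethoxyphenyl)-2-(4-methoxyphenyl)but-2-enoate (E/Z mixture) | COC(=O)C(c1ccc(OC)cc1)=C(Cl)[C@H](O[Si](C)(C)C(C)(C)C)c1ccc(OC)c(OC)c1 | intermediate
8 | methyl 2-hydroxyacetate (methyl glycolate) | COC(=O)CO | starting material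
9 | methyl (4R)-4-[(tert-butyldimethylsilyl)oxy]-4-(3,4-dimethoxyphenyl)-3-(2-methoxy-2-oxoethoxy)-2-(4-methoxyphenyl)but-2-enoate (E/Z mixture) | COC(=O)COC(=C(C(=O)OC)c1ccc(OC)cc1)[C@H](O[Si](C)(C)C(C)(C)C)c1ccc(OC)c(OC)c1 | intermediate
10 | methyl 5-[(R)-[(tert-butyldimethylsilyl)oxy](3,4-dimethoxyphenyl)methyl]-3-hydroxy-4-(4-methoxyphenyl)furan-2-carboxylate | COC(=O)c1oc([C@H](O[Si](C)(C)C(C)(C)C)c2ccc(OC)c(OC)c2)c(-c2ccc(OC)cc2)c1O | intermediate
11 | 5-[(R)-[(tert-butyldimethylsilyl)oxy](3,4-dimethoxyphenyl)methyl]-3-hydroxy-4-(4-methoxyphenyl)furan-2-carboxylic acid | OC(=O)c1oc([C@H](O[Si](C)(C)C(C)(C)C)c2ccc(OC)c(OC)c2)c(-c2ccc(OC)cc2)c1O | intermediate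
12 | 5-[(R)-[(tert-butyldimethylsilyl)oxy](3,4-dimethoxyphenyl)methyl]-4-(4-methoxyphenyl)furan-3(2H)-one | O=C1COC([C@H](O[Si](C)(C)C(C)(C)C)c2ccc(OC)c(OC)c2)=C1c1ccc(OC)cc1 | intermediate
13 | 5-[(R)-(3,4-dimethoxyphenyl)(hydroxy)methyl]-4-(4-methoxyphenyl)furan-3(2H)-one | O=C1COC([C@H](O)c2ccc(OC)c(OC)c2)=C1c1ccc(OC)cc1 | intermediate
14 | (4S,5S)-5-[(R)-(3,4-dimethoxyphenyl)(hydroxy)methyl]-4-(4-methoxyphenyl)oxolan-3-one | COc1ccc([C@H]2[C@@H]([C@H](O)c3ccc(OC)c(OC)c3)OCC2=O)cc1 | intermediate
15 | (3S,4R,5S)-5-[(R)-(3,4-dimethoxyphenyl)(hydroxy)methyl]-4-(4-methoxyphenyl)oxolan-3-ol | COc1ccc([C@H]2[C@@H]([C@H](O)c3ccc(OC)c(OC)c3)OC[C@H]2O)cc1 | target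

**Step count and risks**

Total step count: 10. Longest linear sequence: 10 steps (1 → 15); 5 and 8 enter as bought building blocks.

Steps most likely to fail:

1. Step 6. Substitution at the fully substituted, hindered β-carbon may be slow, and base may instead remove the carbinol hydrogen with loss of HCl toward an allenoate, which would erode the configuration of the carbinol centre. The fallback sets out from 6 and comes back at 10. The enol of 6 is O-alkylated with 8 under Mitsunobu conditions (PPh3, DIAD, THF, 0 °C), so that the ether is made at the CH2–O bond under neutral conditions and 7 is not needed. This gives 9, which is now isolated, and KOt-Bu in THF at 0 °C then closes it by Dieckmann condensation to 10. This fallback makes no compound outside the list (F0).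

2. Step 9. The cationic iridium catalyst may fail to bind the tetrasubstituted push–pull alkene, or the cis ketone may partly epimerize at C4. The fallback sets out from 13 and comes back at 15; it sets C5 first and then C4 and C3 together.
   - Hydrogenation of 13 over 5% Rh on Al2O3 in EtOAc, with the surface approaching the hydroxyl face of the same rotamer, should give (5S)-5-[(R)-(3,4-dimethoxyphenyl)(hydroxy)methyl]-4-(4-methoxyphenyl)oxolan-3-one as a mixture of C4 epimers F1.
   - TBSOTf and Et3N in CH2Cl2 silylate the hydroxyl and convert both epimers into one aryl-conjugated silyl enol ether, (2S)-4-[(tert-butyldimethylsilyl)oxy]-2-{(R)-[(tert-butyldimethylsilyl)oxy](3,4-dimethoxyphenyl)methyl}-3-(4-methoxyphenyl)-2,5-dihydrofuran F2.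
   - Hydrogenation over Pd/C from the face opposite to the side chain places the aryl and silyloxy groups cis to it and gives the bis(tert-butyldimethylsilyl) ether of 15 F3.
   - Bu4NF in THF then gives 15.

3. Step 4. Proton transfer from the amide α-carbon to the enolate may compete with addition, leading to racemization and low conversion. The fallback sets out from 3 and comes back at 6.
   - Reduction of 3 with i-Bu2AlH in CH2Cl2 at −78 °C gives (2R)-2-[(tert-butyldimethylsilyl)oxy]-2-(3,4-dimethoxyphenyl)acetaldehyde F4.
   - Aldol addition of the lithium enolate of 5 (LiN(i-Pr)2, THF, −78 °C), which is fast at an aldehyde, gives methyl (4R)-4-[(tert-butyldimethylsilyl)oxy]-4-(3,4-dimethoxyphenyl)-3-hydroxy-2-(4-methoxyphenyl)butanoate F5 as a diastereomer mixture.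
   - Oxidation with Dess–Martin periodinane gives 6.

Further compounds
F0 | step 6 | none | none
F1 | step 9 | (5S)-5-[(R)-(3,4-dimethoxyphenyl)(hydroxy)methyl]-4-(4-methoxyphenyl)oxolan-3-one, mixture of C4 epimers | COc1ccc(C2[C@@H]([C@H](O)c3ccc(OC)c(OC)c3)OCC2=O)cc1
F2 | step 9 | (2S)-4-[(tert-butyldimethylsilyl)oxy]-2-{(R)-[(tert-butyldimethylsilyl)oxy](3,4-dimethoxyphenyl)methyl}-3-(4-methoxyphenyl)-2,5-dihydrofuran | COc1ccc(C2=C(O[Si](C)(C)C(C)(C)C)CO[C@@H]2[C@H](O[Si](C)(C)C(C)(C)C)c2ccc(OC)c(OC)c2)cc1
F3 | step 9 | bis(tert-butyldimethylsilyl) ether of 15 (all-cis ring) | COc1ccc([C@H]2[C@@H]([C@H](O[Si](C)(C)C(C)(C)C)c3ccc(OC)c(OC)c3)OC[C@H]2O[Si](C)(C)C(C)(C)C)cc1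
F4 | step 4 | (2R)-2-[(tert-butyldimethylsilyl)oxy]-2-(3,4-dimethoxyphenyl)acetaldehyde | O=C[C@H](O[Si](C)(C)C(C)(C)C)c1ccc(OC)c(OC)c1
F5 | step 4 | methyl (4R)-4-[(tert-butyldimethylsilyl)oxy]-4-(3,4-dimethoxyphenyl)-3-hydroxy-2-(4-methoxyphenyl)butanoate (mixture at C2 and C3) | COC(=O)C(c1ccc(OC)cc1)C(O)[C@H](O[Si](C)(C)C(C)(C)C)c1ccc(OC)c(OC)c1
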